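Retrosynthetic overview
- The target is a constitutional isomer of an acyclic, achiral curcuminoid. Cut ring bond C1–C2 and move one H from C5 back to C1, and the result is 4-[(2E,4E)-5-(3,4-dimethoxyphenyl)penta-2,4-dienyl]curcumin. C1 is the quaternary carbon, the old curcumin C4, and is not stereogenic because its two feruloyl arms are identical. C2 is the only stereocentre and is both benzylic to the 3,4-dimethoxyphenyl ring and allylic to C3=C4.
- In the forward direction, one enantioselective Pd-catalysed cycloisomerisation puts a proton on the diene terminus and joins the diketone carbon to the benzylic end of the aryl-allyl-Pd unit. It closes the only new ring (the cyclohexene), builds the quaternary carbon, sets C2 and places C3=C4. It is the last step and needs no protecting group.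
- The precursor comes from a 3-dienylacetylacetone and two vanillin units by a two-directional boron-templated aldol condensation that installs both identical arms at once.
- The dienyl diketone comes from acetylacetone and a pentadienyl carbonate (Tsuji–Trost). The carbonate comes from 3,4-dimethoxycinnamaldehyde and vinylmagnesium bromide.

Key step: step 4

Remarks and assumptions
- Locants: the cyclohexene is numbered C1 (quaternary), C2 (CH–Ar), C3=C4, C5H2, C6H2. The dienyl chain runs from C1′ (CH2 on the diketone carbon) to C5′ (CH–Ar). The central curcumin carbon is C4. The mapping is C5′→C2, C4′→C3, C3′→C4, C2′→C5, C1′→C6.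
- All 1,3-diketones are drawn as diketo tautomers. Catalyst-bound Pd species never exceed the catalyst loading, so they are described in the Why lines and not numbered.
- The (S)-ligand is written in step 4. The closing allyl terminus differs from that of the intermolecular precedents, so the sense of induction has to be read from the first run, by comparison with material from the stereospecific fallback. The equally available (R)-ligand is used if the mirror image forms.

Step 1
Reactants: 1 (E)-3,4-dimethoxycinnamaldehyde; 2 vinylmagnesium bromide
Product: 4 racemic (E)-1-(3,4-dimethoxyphenyl)penta-1,4-dien-3-yl methyl carbonate, via bromomagnesium (E)-1-(3,4-dimethoxyphenyl)penta-1,4-dien-3-olate 3 (not isolated)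
Conditions: 2 (1.1 equiv), THF, −78 → 0 °C; then ClCO2Me (1.3 equiv), 0 °C → rt; short plug of Et3N-deactivated silica, used promptly
Reagents that add atoms: methyl chloroformate, COC(=O)Cl
Why: 1,2-addition of the vinyl Grignard reagent to the enal is followed by O-acylation of the alkoxide in the same flask, and the carbinol centre is racemic on purpose because it is erased in the η3-pentadienyl complex of step 2.

Step 2
Reactants: 4 racemic pentadienyl methyl carbonate; 5 pentane-2,4-dione (acetylacetone)
Product: 6 3-[(2E,4E)-5-(3,4-dimethoxyphenyl)penta-2,4-dien-1-yl]pentane-2,4-dione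
Conditions: Pd(PPh3)4 (2 mol %), 5 (3 equiv), THF, 25–40 °C
Reagents that add atoms: none
Why: In this Tsuji–Trost allylic alkylation Pd(0) ionises the bis-allylic carbonate, loss of CO2 gives methoxide that deprotonates 5, the soft enolate attacks the unsubstituted terminus of the styryl-substituted syn-η3-allyl to give the fully conjugated (2E,4E)-diene, and the excess of 5 suppresses a second alkylation.

Step 3
Reactants: 6 dienyl diketone; 7 vanillin (2.1 equiv)
Product: 10 (1E,6E)-4-[(2E,4E)-5-(3,4-dimethoxyphenyl)penta-2,4-dien-1-yl]-1,7-bis(4-hydroxy-3-methoxyphenyl)hepta-1,6-diene-3,5-dione (4-dienylcurcumin, achiral), via the dibutoxyboron chelate of the dienyl diketone enolate 8 (not isolated), via the dibutoxyboron chelate of the dienylcurcumin enolate 9 (not isolated)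
Conditions: B(OnBu)3 (2.5 equiv), B2O3 (0.7 equiv), EtOAc, 75 °C; then 7, nBuNH2 (0.3 equiv, slow addition), 75 °C; then 10% aq AcOH, 40 °C
Reagents that add atoms: none
Why: This boron-templated double Claisen–Schmidt (Pabon-type) condensation is known for 3-alkyl- and 3-allylpentane-2,4-diones; chelation masks C3–H, the vanillin imine condenses at both terminal methyl groups, loss of water gives the (E)-enones, and the free phenols and the diene tolerate the near-neutral medium and the weak-acid hydrolysis.

Step 4
Reactants: 10 4-dienylcurcumin
Product: 12 (2E,2′E)-1,1′-[(2R)-2-(3,4-dimethoxyphenyl)cyclohex-3-ene-1,1-diyl]bis[3-(4-hydroxy-3-methoxyphenyl)prop-2-en-1-one] (target), via the O-closed isomer (E)-1-{(2S)-2-[(E)-3,4-dimethoxystyryl]-6-[(E)-4-hydroxy-3-methoxystyryl]-3,4-dihydro-2H-pyran-5-yl}-3-(4-hydroxy-3-methoxyphenyl)prop-2-en-1-one 11 (not isolated)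
Conditions: [(η3-C3H5)Pd((S)-(CF3)3-tBu-PHOX)]BArF4 (5 mol %), Et3N (0.5 equiv), [Et3NH]BArF4 (5 mol %), CH2Cl2 (0.02 M), Ar, 25 → 40 °C
Reagents that add atoms: none
Why: Proposed new method: Et3NH+ protonates the Pd(0)-bound s-cis diene of 10 at C2′, the alkyl-bearing diene terminus, which gives the aryl-conjugated η3-allyl over C3′–C5′ directly with the tether in the anti position, and the tethered enolate carbon C4 of the 1,3-diketone then attacks the benzylic terminus C5′ on the face away from Pd, so that 10 is isomerised to 12 without any added atom. The closest known reaction types are the Pd–PHOX-catalysed enantioselective intermolecular hydroalkylation of 1-aryl-4-alkyl-1,3-dienes with 1,3-diketones (same protonation site, same allyl unit, same nucleophile class) and the Pd(0)-catalysed oxygen-to-carbon allyl shifts that turn vinyl-substituted cyclic enol ethers into carbocycles; what is new is the intramolecular closure at the aryl-bearing allyl terminus. The cyclohexene closes in the endo mode (all three allyl carbons become ring members C2–C4, and the cis-alkene follows from the anti allyl); the competing 4-exo C-closure would give a strained 1,1-diacyl-2-styrylcyclobutane and the 6-exo O-closure gives dihydropyran 11, and both keep a stabilised diketonate as allylic leaving group that Pd(0) re-ionises, so the unstrained C1–C2 bond is the sink. The only stereocentre, C2, is set by the ligand: the two allyl faces exchange through reversible protonation and deprotonation via the free diene (Curtin–Hammett situation), attack occurs trans to phosphorus, and the tert-butyl group of the oxazoline decides which diastereomeric allyl complex closes; C1 needs no control because its two feruloyl groups are identical, and (S)-11 correlates with (R)-12 through ionisation and attack, each with inversion. The step needs intra- over intermolecular addition (secured by high dilution and the six-membered transition state), carbon over phenol-oxygen addition (O–H additions to dienes are reversible and close to thermoneutral, while C–C formation is not reversible) and an untouched pair of cinnamoyl enones (they bind Pd(0) only reversibly, as dba does, and are poor partners for a hindered soft enolate).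

Compound list
1 | (E)-3,4-dimethoxycinnamaldehyde | COc1ccc(/C=C/C=O)cc1OC | starting material
2 | vinylmagnesium bromide | C=C[Mg]Br | starting material
3 | bromomagnesium (E)-1-(3,4-dimethoxyphenyl)penta-1,4-dien-3-olate (racemic) | C=CC(O[Mg]Br)/C=C/c1ccc(OC)c(OC)c1 | intermediate
4 | (E)-1-(3,4-dimethoxyphenyl)penta-1,4-dien-3-yl methyl carbonate (racemic) | COC(=O)OC(C=C)/C=C/c1ccc(OC)c(OC)c1 | intermediate
5 | pentane-2,4-dione (acetylacetone) | CC(=O)CC(C)=O | starting material
6 | 3-[(2E,4E)-5-(3,4-dimethoxyphenyl)penta-2,4-dien-1-yl]pentane-2,4-dione | CC(=O)C(C/C=C/C=C/c1ccc(OC)c(OC)c1)C(C)=O | intermediate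
7 | vanillin | COc1cc(C=O)ccc1O | starting material
8 | dibutoxyboron chelate of the dienyl diketone enolate | CC1=C(C/C=C/C=C/c2ccc(OC)c(OC)c2)C(C)=[O+][B-](OCCCC)(OCCCC)O1 | intermediate
9 | dibutoxyboron chelate of the dienylcurcumin enolate | COc1cc(/C=C/C2=C(C/C=C/C=C/c3ccc(OC)c(OC)c3)C(/C=C/c3ccc(O)c(OC)c3)=[O+][B-](OCCCC)(OCCCC)O2)ccc1O | intermediate
10 | 4-[(2E,4E)-5-(3,4-dimethoxyphenyl)penta-2,4-dien-1-yl]curcumin | COc1cc(/C=C/C(=O)C(C/C=C/C=C/c2ccc(OC)c(OC)c2)C(=O)/C=C/c2ccc(O)c(OC)c2)ccc1O | intermediate
11 | (2S)-2-styryl-3,4-dihydro-2H-pyran isomer (O-closed) | COc1cc(/C=C/C(=O)C2=C(/C=C/c3ccc(O)c(OC)c3)O[C@H](/C=C/c3ccc(OC)c(OC)c3)CC2)ccc1O | intermediate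
12 | (2E,2′E)-1,1′-[(2R)-2-(3,4-dimethoxyphenyl)cyclohex-3-ene-1,1-diyl]bis[3-(4-hydroxy-3-methoxyphenyl)prop-2-en-1-one] | COc1cc(/C=C/C(=O)C2(C(=O)/C=C/c3ccc(O)c(OC)c3)CCC=C[C@@H]2c2ccc(OC)c(OC)c2)ccc1O | target

Total step count: 4
Longest linear sequence: 4 steps (1 → 4 → 6 → 10 → 12)

Steps most likely to fail

1. Step 4 (Proposed new method).
- What may go wrong: the closure may stall at the oxygen-bound isomer. Facial selectivity may be poor because the closing terminus is not that of the precedents. The catalyst may be tied up by the cinnamoyl enones. A thermal intramolecular Diels–Alder reaction between the diene and a cinnamoyl C=C may compete.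
- Fallback (known chemistry, from 10, back to the route at 11 and then 12): a catalytic amount of an achiral Brønsted acid (diphenyl phosphate, CH2Cl2, −20 °C) protonates the electron-rich aryl diene at C2′. The enol oxygen traps the extended allyl cation at C3′, in the way 2-prenyl-1,3-dicarbonyl enols close to dihydropyrans under acid, which gives the racemic dihydropyran F1. Preparative chromatography on a chiral stationary phase separates 11 from its (R)-enantiomer F2, and F2 is returned to F1 with the same acid through reversible ionisation. Heating 11 in degassed o-xylene (about 140 °C, BHT, base-washed glass) then triggers the Claisen rearrangement known for 2-alkenyl-3,4-dihydro-2H-pyrans. It runs through a boat, bicyclo[2.2.2]-like transition state, breaks O1–C2 and forms the bond from C5 to the styryl terminus on the same allyl face. The ring forces the new C3=C4 to be cis, so the (E)-styryl geometry and the (S) C–O centre translate uniquely into the (R) C–C centre of 12.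

2. Step 3.
- What may go wrong: the hindered 3-substituted diketone may form its chelate slowly. The reaction may stop after one condensation. The diene may be attacked by acid during hydrolysis of the boron complex.
- Fallback (from 4, back at 10): the order of bond formation is reversed. Commercial curcumin F3 already carries both arms. It is used in excess and dienylated at C4 with carbonate 4 under Tsuji–Trost conditions (Pd(PPh3)4, THF–DMF, rt). Phenol O-dienyl ethers that form on the way are re-ionised by Pd(0), whereas the C4–C1′ bond is not, so the material should collect in 10.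

3. Step 2.
- What may go wrong: the enolate may attack the internal or benzylic position of the pentadienyl-Pd unit. A second alkylation may occur. The labile carbonate may solvolyse or transpose before it reaches the catalyst.
- Fallback (from 3, back at 6): the π-allyl chemistry is replaced by an SN2 reaction on a geometry-defined halide. An aqueous NH4Cl quench of 3 gives the dienol (E)-1-(3,4-dimethoxyphenyl)penta-1,4-dien-3-ol F4. PBr3 (Et2O, −20 °C) converts it, with allylic transposition, into the fully conjugated primary bromide (2E,4E)-5-(3,4-dimethoxyphenyl)penta-2,4-dienyl bromide F5, which is used crude. F5 alkylates sodium acetylacetonate (5, NaH, THF, 0 °C) to give 6.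

Further compounds
F1 | step 4 | racemic 2-styryl-3,4-dihydro-2H-pyran isomer (rac-11) | COc1cc(/C=C/C(=O)C2=C(/C=C/c3ccc(O)c(OC)c3)OC(/C=C/c3ccc(OC)c(OC)c3)CC2)ccc1O
F2 | step 4 | (2R)-enantiomer of 11 | COc1cc(/C=C/C(=O)C2=C(/C=C/c3ccc(O)c(OC)c3)O[C@@H](/C=C/c3ccc(OC)c(OC)c3)CC2)ccc1O
F3 | step 3 | curcumin | COc1cc(/C=C/C(=O)CC(=O)/C=C/c2ccc(O)c(OC)c2)ccc1O
F4 | step 2 | (E)-1-(3,4-dimethoxyphenyl)penta-1,4-dien-3-ol (racemic) | OC(C=C)/C=C/c1ccc(OC)c(OC)c1
F5 | step 2 | (2E,4E)-5-(3,4-dimethoxyphenyl)penta-2,4-dienyl bromide | BrC/C=C/C=C/c1ccc(OC)c(OC)c1
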